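The cyclohexene ring (C1 = CH–OAc, C2 and C3 = diol carbons, C4=C5 = alkene, C5 carrying exocyclic C7, C6 = CH–OBz) is disconnected between C5 and C6. The C6 carbinol next to the C7-bearing alkene carbon C5 is a reduced Morita–Baylis–Hillman motif, so an intramolecular Morita–Baylis–Hillman reaction of an open-chain (E)-enal/α-acetoxy aldehyde forms the C5–C6 bond, closes the carbocycle and sets C6 in one operation. The precursor comes from 3,4-O-isopropylidene-D-mannitol, which supplies C1–C3; its trans-acetonide steers C6–O anti to C1–OAc. Luche reduction, double benzoylation and acetal hydrolysis complete the route.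

Key step: step 6

Remark on the chemistry and labels: the atom labels C1–C7 defined above are used for the corresponding atoms of all intermediates. In the sugar names of the open-chain compounds, hept positions 1, 2, 3, 4, 5, 6, 7 are C7, C5, C4, C3, C2, C1, C6. Compound 2 is drawn as the open-chain aldehyde although it may rest as a hemiacetal. Compounds 1 and 3 are taken as commercially available.

Step 1
Reactants: 1 3,4-O-isopropylidene-D-mannitol
Product: 2 2,3-O-isopropylidene-D-arabinose (aldehydo form)
Conditions: NaIO4 (1.0 equiv, added in portions), NaHCO3, THF/H2O, 0 °C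
Reagents that add atoms: none
Why: Periodate glycol cleavage (Malaprade oxidation) with one equivalent should cut only one of the two equivalent terminal diols, because the mono-cleaved δ-hydroxy aldehyde can rest as a pyranose hemiacetal without a free vicinal diol and the doubly cleaved dialdehyde stays in the aqueous phase; the three stereocenters (later C3, C2, C1) are untouched.

Step 2
Reactants: 2 2,3-O-isopropylidene-D-arabinose; 3 (triphenylphosphoranylidene)acetaldehyde
Product: 4 (E)-2,3-dideoxy-4,5-O-isopropylidene-D-arabino-hept-2-enose (enal with free C1 and C6 hydroxyls)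
Conditions: Ph3P=CHCHO (1.1 equiv), THF, 50 °C
Reagents that add atoms: none
Why: Wittig olefination of the aldehyde (hemiacetal) with a stabilised ylide, E-selective as usual for stabilised ylides; no stereocenter is formed.

Step 3
Reactants: 4 (E)-2,3-dideoxy-4,5-O-isopropylidene-D-arabino-hept-2-enose
Product: 6 (E)-6-O-acetyl-7-O-(tert-butyldimethylsilyl)-2,3-dideoxy-4,5-O-isopropylidene-D-arabino-hept-2-enose, via mono-silyl ether 5 (not isolated)
Conditions: TBSCl (1.05 equiv), imidazole, CH2Cl2, −10 °C; then Ac2O, pyridine, DMAP (cat.), rt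
Reagents that add atoms: tert-butyldimethylsilyl chloride CC(C)(C)[Si](C)(C)Cl; acetic anhydride CC(=O)OC(C)=O
Why: Silylation is selective for the primary C6 hydroxyl on steric grounds, and the remaining secondary C1 hydroxyl is then acetylated in the same flask by DMAP-catalysed acylation.

Step 4
Reactants: 6 (E)-6-O-acetyl-7-O-(tert-butyldimethylsilyl)-2,3-dideoxy-4,5-O-isopropylidene-D-arabino-hept-2-enose
Product: 7 (E)-6-O-acetyl-2,3-dideoxy-4,5-O-isopropylidene-D-arabino-hept-2-enose (primary C6 alcohol)
Conditions: HF·pyridine, pyridine/THF, 0 °C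
Reagents that add atoms: none
Why: Fluoride cleavage of the primary silyl ether under buffered acidic conditions, chosen because they should not drive the C1 acetate onto the freed C6 hydroxyl as basic fluoride can; acetonide and enal are inert.

Step 5
Reactants: 7 (E)-6-O-acetyl-2,3-dideoxy-4,5-O-isopropylidene-D-arabino-hept-2-enose
Product: 8 (E)-6-O-acetyl-2,3-dideoxy-4,5-O-isopropylidene-D-arabino-hept-2-enodialdose (enal at C7, α-acetoxy aldehyde at C6)
Conditions: Dess–Martin periodinane, CH2Cl2, 0 °C to rt; used crude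
Reagents that add atoms: none
Why: Dess–Martin oxidation of the primary alcohol to the aldehyde under neutral conditions that should not epimerise the α-acetoxy center C1.

Step 6
Reactants: 8 (E)-6-O-acetyl-2,3-dideoxy-4,5-O-isopropylidene-D-arabino-hept-2-enodialdose
Product: 9 (1R,2S,3R,6S)-1-acetoxy-6-hydroxy-2,3-(isopropylidenedioxy)cyclohex-4-ene-5-carbaldehyde (C1–OAc and C2–O on one face, C3–O and C6–OH on the other, acetonide trans-fused)
Conditions: PMe3 (0.5 equiv), t-AmOH, 0 °C to rt, 0.02 M
Reagents that add atoms: none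
Why: Intramolecular Morita–Baylis–Hillman reaction: PMe3 adds to C4 of the enal, the phosphonium enolate attacks the C6 aldehyde through C5, and proton transfer with E1cB loss of PMe3 restores C4=C5 as the ring alkene, so the (E)-geometry of 8 is no obstacle and the step is a net isomerisation. The closest known reaction type is the phosphine- or amine-mediated cyclisation of ω-formyl enals, enones and enoates to 6-hydroxycyclohex-1-ene carbonyl compounds. The cyclohexene ring closes in a 6-(enolexo)-exo-trig aldol step. The only new stereocenter, C6, is substrate-controlled: the trans-fused acetonide holds the C2 and C3 oxygens equatorial, which places C1–OAc axial, and the aldehyde oxygen should take the pseudoaxial position anti to it (opposed C–O dipoles, no A(1,2) clash with the C5 formyl group), giving the 1,6-trans (6S) alcohol, an outcome that reversibility of the aldol step before elimination should reinforce. The step needs conjugate addition to the enal instead of base chemistry at the α-acetoxy aldehyde (epimerisation at C1, β-elimination of the C2 oxygen) and intramolecular instead of intermolecular aldol reaction; a weakly basic, strongly nucleophilic phosphine in a protic solvent at high dilution should secure both. In 9 the trans-diaxial C1–OAc and C6–OH cannot exchange the acetyl group.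

Step 7
Reactants: 9 (1R,2S,3R,6S)-1-acetoxy-6-hydroxy-2,3-(isopropylidenedioxy)cyclohex-4-ene-5-carbaldehyde
Product: 10 (1R,2S,3R,6S)-1-acetoxy-5-(hydroxymethyl)-2,3-(isopropylidenedioxy)cyclohex-4-en-6-ol
Conditions: NaBH4, CeCl3·7H2O, MeOH, −40 °C
Reagents that add atoms: none
Why: Luche reduction gives 1,2-selective hydride addition to the enal carbonyl and should leave the acetate and the alkene untouched at low temperature; no stereocenter is formed.

Step 8
Reactants: 10 (1R,2S,3R,6S)-1-acetoxy-5-(hydroxymethyl)-2,3-(isopropylidenedioxy)cyclohex-4-en-6-ol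
Product: 11 (1R,2S,3R,6S)-1-acetoxy-6-benzoyloxy-5-(benzoyloxymethyl)-2,3-(isopropylidenedioxy)cyclohex-4-ene
Conditions: BzCl (2.5 equiv), pyridine, DMAP (cat.), CH2Cl2, 0 °C to rt
Reagents that add atoms: benzoyl chloride O=C(Cl)c1ccccc1
Why: DMAP-catalysed acylation of the primary allylic C7 hydroxyl and the secondary C6 hydroxyl; acetyl migration is excluded because C1–OAc and C6–OH are held trans-diaxial by the trans-fused acetonide.

Step 9
Reactants: 11 (1R,2S,3R,6S)-1-acetoxy-6-benzoyloxy-5-(benzoyloxymethyl)-2,3-(isopropylidenedioxy)cyclohex-4-ene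
Product: 12 (1S,2S,3R,6S)-1-acetoxy-6-benzoyloxy-5-(benzoyloxymethyl)cyclohex-4-ene-2,3-diol (CNP0213675.1; the C1 descriptor changes only through substituent ranking, not configuration)
Conditions: AcOH/H2O (4:1), 40 °C
Reagents that add atoms: none
Why: Acid-catalysed acetal hydrolysis; the strained trans-fused dioxolane should open under mild aqueous acid that leaves the acetate and benzoates in place and does not promote base-type acyl migration to the freed C2 hydroxyl.

Compound list
1 | 3,4-O-isopropylidene-D-mannitol, (4R,5R)-4,5-bis[(1R)-1,2-dihydroxyethyl]-2,2-dimethyl-1,3-dioxolane | OC[C@@H](O)[C@H]1OC(C)(C)O[C@@H]1[C@H](O)CO | starting material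
2 | 2,3-O-isopropylidene-D-arabinose (aldehydo form), (4S,5R)-5-[(1R)-1,2-dihydroxyethyl]-2,2-dimethyl-1,3-dioxolane-4-carbaldehyde | O=C[C@H]1OC(C)(C)O[C@@H]1[C@H](O)CO | intermediate
3 | (triphenylphosphoranylidene)acetaldehyde | O=CC=P(c1ccccc1)(c1ccccc1)c1ccccc1 | starting material
4 | (E)-2,3-dideoxy-4,5-O-isopropylidene-D-arabino-hept-2-enose | O=C/C=C/[C@H]1OC(C)(C)O[C@@H]1[C@H](O)CO | intermediate
5 | (E)-7-O-(tert-butyldimethylsilyl)-2,3-dideoxy-4,5-O-isopropylidene-D-arabino-hept-2-enose | O=C/C=C/[C@H]1OC(C)(C)O[C@@H]1[C@H](O)CO[Si](C)(C)C(C)(C)C | intermediate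
6 | (E)-6-O-acetyl-7-O-(tert-butyldimethylsilyl)-2,3-dideoxy-4,5-O-isopropylidene-D-arabino-hept-2-enose | O=C/C=C/[C@H]1OC(C)(C)O[C@@H]1[C@H](OC(C)=O)CO[Si](C)(C)C(C)(C)C | intermediate
7 | (E)-6-O-acetyl-2,3-dideoxy-4,5-O-isopropylidene-D-arabino-hept-2-enose | O=C/C=C/[C@H]1OC(C)(C)O[C@@H]1[C@H](OC(C)=O)CO | intermediate
8 | (E)-6-O-acetyl-2,3-dideoxy-4,5-O-isopropylidene-D-arabino-hept-2-enodialdose | O=C/C=C/[C@H]1OC(C)(C)O[C@@H]1[C@H](OC(C)=O)C=O | intermediate
9 | (1R,2S,3R,6S)-1-acetoxy-6-hydroxy-2,3-(isopropylidenedioxy)cyclohex-4-ene-5-carbaldehyde | CC(=O)O[C@H]1[C@H]2OC(C)(C)O[C@@H]2C=C(C=O)[C@@H]1O | intermediate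
10 | (1R,2S,3R,6S)-1-acetoxy-5-(hydroxymethyl)-2,3-(isopropylidenedioxy)cyclohex-4-en-6-ol | CC(=O)O[C@H]1[C@H]2OC(C)(C)O[C@@H]2C=C(CO)[C@@H]1O | intermediate
11 | (1R,2S,3R,6S)-1-acetoxy-6-benzoyloxy-5-(benzoyloxymethyl)-2,3-(isopropylidenedioxy)cyclohex-4-ene | CC(=O)O[C@H]1[C@H]2OC(C)(C)O[C@@H]2C=C(COC(=O)c2ccccc2)[C@@H]1OC(=O)c1ccccc1 | intermediate
12 | (1S,2S,3R,6S)-1-acetoxy-6-benzoyloxy-5-(benzoyloxymethyl)cyclohex-4-ene-2,3-diol (CNP0213675.1) | CC(=O)O[C@H]1[C@@H](O)[C@H](O)C=C(COC(=O)c2ccccc2)[C@@H]1OC(=O)c1ccccc1 | target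

Total step count: 9. Longest linear sequence: 9 steps (from 1).

Steps most likely to fail

Step 6. The Lewis base may epimerise C1 or eliminate the C2 oxygen from the α-acetoxy aldehyde before ring closure, oligomerisation may compete, or the facial selectivity at C6 may be poor. Fallback: close the same C5–C6 bond by a Nozaki–Hiyama–Kishi reaction of a vinyl iodide, which needs no base. It sets out from 6: α-iodination of the enal (I2, pyridine, DMAP (cat.), CH2Cl2) should give the (Z)-2-iodo enal F1. Luche reduction (NaBH4, CeCl3·7H2O, MeOH, −40 °C) gives the iodo allylic alcohol F2, and BzCl/pyridine gives the benzoate F3. HF·pyridine frees the primary alcohol F4, and Dess–Martin oxidation gives the α-acetoxy aldehyde F5. CrCl2 (excess) with NiCl2 (cat.) in DMSO at rt under high dilution should add the vinyl chromium species at C5 to the C6 aldehyde with retention of alkene geometry, giving the cyclohexenol F6. Benzoylation of its C6 hydroxyl (BzCl, pyridine, DMAP) returns to the route at 11.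

Step 1. Cleavage may not stop after the first diol and may run on to the C2-symmetric dialdehyde. Fallback: tell the two termini apart by protection instead of stoichiometry. It sets out from 1: acetonation (2,2-dimethoxypropane, TsOH, acetone) gives the triacetonide F7, and controlled hydrolysis (70% aq. AcOH, 40 °C, over-hydrolysed material recycled) removes one terminal acetonide to give the diol F8. Exhaustive cleavage of its single free diol (NaIO4, aq. NaHCO3, CH2Cl2) gives the protected aldehyde F9, and Wittig reaction with 3 (toluene, 60 °C) gives the diacetonide enal F10. Selective hydrolysis of the terminal acetonide (aq. AcOH, rt) returns to the route at 4.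

Step 2. The weakly nucleophilic formyl ylide may react sluggishly with the hemiacetal form of 2, the product enal may be homologated a second time, or the primary hydroxyl may add to the enal. Fallback: build the enal through the ester oxidation level. It sets out from 2: the ester ylide Ph3P=CHCO2Et (THF, 60 °C), which reacts reliably with lactols, gives the (E)-enoate F11. DIBAL-H (CH2Cl2, −78 °C) gives the allylic alcohol (triol) F12. MnO2 (CH2Cl2, rt), which oxidises only the allylic hydroxyl, returns to the route at 4.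

Further compounds
F1 | step 6 | (Z)-2-iodo derivative of 6, (2Z)-6-O-acetyl-7-O-(tert-butyldimethylsilyl)-2,3-dideoxy-2-iodo-4,5-O-isopropylidene-D-arabino-hept-2-enose | O=C/C(I)=C/[C@H]1OC(C)(C)O[C@@H]1[C@H](OC(C)=O)CO[Si](C)(C)C(C)(C)C
F2 | step 6 | (2Z)-6-O-acetyl-7-O-(tert-butyldimethylsilyl)-2,3-dideoxy-2-iodo-4,5-O-isopropylidene-D-arabino-hept-2-enitol (C7 allylic alcohol) | OC/C(I)=C/[C@H]1OC(C)(C)O[C@@H]1[C@H](OC(C)=O)CO[Si](C)(C)C(C)(C)C
F3 | step 6 | C7 benzoate of F2 | O=C(OC/C(I)=C/[C@H]1OC(C)(C)O[C@@H]1[C@H](OC(C)=O)CO[Si](C)(C)C(C)(C)C)c1ccccc1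
F4 | step 6 | desilylated F3 (free primary C6 alcohol) | O=C(OC/C(I)=C/[C@H]1OC(C)(C)O[C@@H]1[C@H](OC(C)=O)CO)c1ccccc1
F5 | step 6 | C6 aldehyde from F4 (vinyl iodide with α-acetoxy aldehyde) | O=C(OC/C(I)=C/[C@H]1OC(C)(C)O[C@@H]1[C@H](OC(C)=O)C=O)c1ccccc1
F6 | step 6 | (1R,2S,3R,6S)-1-acetoxy-5-(benzoyloxymethyl)-2,3-(isopropylidenedioxy)cyclohex-4-en-6-ol | CC(=O)O[C@H]1[C@H]2OC(C)(C)O[C@@H]2C=C(COC(=O)c2ccccc2)[C@@H]1O
F7 | step 1 | 1,2:3,4:5,6-tri-O-isopropylidene-D-mannitol | CC1(C)OC[C@@H](O1)[C@H]2OC(C)(C)O[C@@H]2[C@H]3COC(C)(C)O3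
F8 | step 1 | 3,4:5,6-di-O-isopropylidene-D-mannitol | OC[C@@H](O)[C@H]1OC(C)(C)O[C@@H]1[C@H]2COC(C)(C)O2
F9 | step 1 | 2,3:4,5-di-O-isopropylidene-aldehydo-D-arabinose | O=C[C@H]1OC(C)(C)O[C@@H]1[C@H]2COC(C)(C)O2
F10 | step 1 | (E)-2,3-dideoxy-4,5:6,7-di-O-isopropylidene-D-arabino-hept-2-enose | O=C/C=C/[C@H]1OC(C)(C)O[C@@H]1[C@H]2COC(C)(C)O2
F11 | step 2 | ethyl (E)-2,3-dideoxy-4,5-O-isopropylidene-D-arabino-hept-2-enonate | CCOC(=O)/C=C/[C@H]1OC(C)(C)O[C@@H]1[C@H](O)CO
F12 | step 2 | (E)-2,3-dideoxy-4,5-O-isopropylidene-D-arabino-hept-2-enitol (1,6,7-triol) | OC/C=C/[C@H]1OC(C)(C)O[C@@H]1[C@H](O)CO
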